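**Strategy.** Everything rests on building ring B instead of buying it. Its carbons C2', C1', C6' and C5' are C3, C4, C5 and C6 of a 2-pyrone that already carries the ring A aryloxy group on C4 and a bromine on C3; C3' and C4' come from an ethynylboronate. One thermal cycloaddition with loss of CO2 forms C2'–C3' and C4'–C5', closes ring B and leaves boron on C4', para to the ether oxygen on C1' and away from the C2' bromine, where it is later exchanged for bromine. The precursor is 3-bromo-4-(2,3,4-tribromo-6-methoxyphenoxy)-2H-pyran-2-one, made from tribrominated guaiacol and 4-bromo-2-pyrone.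

Key step: step 5

Assumption: 4-hydroxy-2H-pyran-2-one and the ethynyl pinacol boronate are taken as purchasable, and threefold bromination of guaiacol is taken to follow the usual directing effects (para and ortho to OH, para to OMe); the target is achiral, so no stereocentre has to be set.

Step 1
Reactants: 1 guaiacol (2-methoxyphenol)
Product: 2 2,3,4-tribromo-6-methoxyphenol
Conditions: Br2 (3.05 equiv), AcOH, 0 °C to rt
Reagents that add atoms: bromine, BrBr
Why: Electrophilic aromatic bromination, in which the free hydroxyl directs para and ortho and the methoxy group directs para, which are exactly the three ring A positions required, while the last C–H (ortho to methoxy, meta to hydroxyl, on a ring already bearing three bromines) is deactivated enough for three equivalents to stop at the tribromide.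

Step 2
Reactants: 3 4-hydroxy-2H-pyran-2-one
Product: 4 4-bromo-2H-pyran-2-one
Conditions: Bu4NBr, P2O5, toluene, 100 °C
Reagents that add atoms: tetrabutylammonium bromide, CCCC[N+](CCCC)(CCCC)CCCC.[Br-]
Why: Deoxybromination of a vinylogous acid, in which P2O5 phosphorylates the enol oxygen and bromide displaces the phosphate at C4 by addition–elimination, as is routine for 4-hydroxy-6-methyl-2-pyrone; a bromide is chosen over a sulfonate so that the phenoxide of the next step finds no sulfur centre to attack.

Step 3
Reactants: 2 2,3,4-tribromo-6-methoxyphenol, 4 4-bromo-2H-pyran-2-one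
Product: 5 4-(2,3,4-tribromo-6-methoxyphenoxy)-2H-pyran-2-one
Conditions: K2CO3, DMF, rt to 50 °C
Reagents that add atoms: none
Why: Nucleophilic vinylic substitution by addition–elimination at C4, the β-carbon of the unsaturated lactone, where the phenoxide adds to give a lactone enolate that expels bromide, as 4-halo-2-pyrones and 4-halocoumarins do with phenols; addition at C6 is reversible and drains back because only the C4 adduct has a leaving group.

Step 4
Reactants: 5 4-(2,3,4-tribromo-6-methoxyphenoxy)-2H-pyran-2-one
Product: 6 3-bromo-4-(2,3,4-tribromo-6-methoxyphenoxy)-2H-pyran-2-one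
Conditions: NBS (1.05 equiv), MeCN, rt to 50 °C
Reagents that add atoms: N-bromosuccinimide, O=C1CCC(=O)N1Br
Why: Electrophilic bromination of a push–pull enol ether, in which C3 (between the lactone carbonyl and the oxygen-bearing C4) is the most nucleophilic carbon of a 4-oxy-2-pyrone, as in the C3 bromination of 4-methoxy-2-pyrones, while the single ring A C–H sits on a ring deactivated by three bromines.

Step 5
Reactants: 6 3-bromo-4-(2,3,4-tribromo-6-methoxyphenoxy)-2H-pyran-2-one, 7 2-ethynyl-4,4,5,5-tetramethyl-1,3,2-dioxaborolane
Product: 9 2-[3-bromo-4-(2,3,4-tribromo-6-methoxyphenoxy)phenyl]-4,4,5,5-tetramethyl-1,3,2-dioxaborolane, via bridged bicyclic lactone 8 (not isolated)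
Conditions: 7 (3 equiv), o-dichlorobenzene, 170 °C, sealed tube
Reagents that add atoms: none
Why: A thermal [4+2] cycloaddition of the alkyne across pyrone C3 and C6 should give the 2-oxabicyclo[2.2.2]octadienone 8, which loses CO2 by retro-[4+2] fragmentation and aromatises; this Diels–Alder/decarboxylation of 2-pyrones with alkynylboronates is an established reaction type, halogenated pyrones included. Ring B is closed by an intermolecular cycloaddition in which both new bonds (C2'–C3' and C4'–C5') form in the same six-membered transition state. No stereocentre has to be controlled, because the two bridgehead centres of racemic 8 are erased when CO2 leaves. The selectivity needed is regiochemical: the boron-bearing alkyne carbon must join C6. The 4-aryloxy group makes the diene a 2-oxybutadiene whose larger HOMO coefficient lies on C3, which pairs with the unsubstituted, electrophilic β-carbon of the boron-conjugated alkyne (para orientation), and the C3 bromine sterically disfavours a neighbouring pinacolboryl group. The aryl bromides, the methyl ether and the diaryl ether linkage should be inert to neutral heating.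

Step 6
Reactants: 9 2-[3-bromo-4-(2,3,4-tribromo-6-methoxyphenoxy)phenyl]-4,4,5,5-tetramethyl-1,3,2-dioxaborolane
Product: 10 1,2,3-tribromo-4-(2,4-dibromophenoxy)-5-methoxybenzene
Conditions: CuBr2 (3 equiv), MeOH/H2O (1:1), 80 °C
Reagents that add atoms: CuBr2, [Cu+2].[Br-].[Br-]
Why: Copper-mediated ipso-bromodeboronation, in which the aryl group passes from boron to divalent copper, a second CuBr2 oxidises the aryl copper species to the trivalent state and C–Br reductive elimination follows; this is a reliable conversion of aryl pinacol boronates into aryl bromides and should leave the existing aryl bromides and both ethers untouched.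

**Compound list**

1 | guaiacol (2-methoxyphenol) | COc1ccccc1O | starting material
2 | 2,3,4-tribromo-6-methoxyphenol (4,5,6-tribromoguaiacol) | COc1cc(Br)c(Br)c(Br)c1O | intermediate
3 | 4-hydroxy-2H-pyran-2-one | OC1=CC(=O)OC=C1 | starting material
4 | 4-bromo-2H-pyran-2-one | BrC1=CC(=O)OC=C1 | intermediate
5 | 4-(2,3,4-tribromo-6-methoxyphenoxy)-2H-pyran-2-one | COc1cc(Br)c(Br)c(Br)c1OC1=CC(=O)OC=C1 | intermediate
6 | 3-bromo-4-(2,3,4-tribromo-6-methoxyphenoxy)-2H-pyran-2-one | COc1cc(Br)c(Br)c(Br)c1OC1=C(Br)C(=O)OC=C1 | intermediate
7 | 2-ethynyl-4,4,5,5-tetramethyl-1,3,2-dioxaborolane | C#CB1OC(C)(C)C(C)(C)O1 | starting material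
8 | 4-bromo-5-(2,3,4-tribromo-6-methoxyphenoxy)-7-(4,4,5,5-tetramethyl-1,3,2-dioxaborolan-2-yl)-2-oxabicyclo[2.2.2]octa-5,7-dien-3-one (bridged bicyclic lactone, racemic, one enantiomer drawn, not isolated) | O=C1O[C@@H]2C=C(Oc3c(OC)cc(Br)c(Br)c3Br)[C@@]1(Br)C=C2B1OC(C)(C)C(C)(C)O1 | intermediate
9 | 2-[3-bromo-4-(2,3,4-tribromo-6-methoxyphenoxy)phenyl]-4,4,5,5-tetramethyl-1,3,2-dioxaborolane | COc1cc(Br)c(Br)c(Br)c1Oc1ccc(cc1Br)B1OC(C)(C)C(C)(C)O1 | intermediate
10 | 1,2,3-tribromo-4-(2,4-dibromophenoxy)-5-methoxybenzene | COc1cc(Br)c(Br)c(Br)c1Oc1ccc(Br)cc1Br | target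

**Step count.** Total: 6 steps. Longest linear sequence: 5 steps (3 to 4 to 5 to 6 to 9 to 10; the branch from 1 is equally long).

**Steps most likely to fail**

Step 5. The cycloaddition may be too slow for the donor-substituted diene, so that thermal degradation of the pyrone or oligomerisation of the alkyne outruns it, or the alkyne may add in the reverse orientation. The fallback gives up ring construction and attaches a preformed ring B. It sets out from 2. Nucleophilic aromatic substitution of the phenoxide on 2-bromo-1-fluoro-4-nitrobenzene (K2CO3, DMF, 80 °C), in which only the fluoride para to the nitro group is activated, should give 1,2,3-tribromo-4-(2-bromo-4-nitrophenoxy)-5-methoxybenzene F1. Reduction with Fe and NH4Cl in EtOH/H2O, which spares aryl bromides, should give 3-bromo-4-(2,3,4-tribromo-6-methoxyphenoxy)aniline F2. Diazotisation (NaNO2, aqueous HBr/AcOH, 0 °C) should give 3-bromo-4-(2,3,4-tribromo-6-methoxyphenoxy)benzenediazonium bromide F3, which is not isolated; Sandmeyer bromination with CuBr on warming then comes back to the route at 10.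

Step 3. Attack of the hindered, weakly nucleophilic phenoxide at C4 may be sluggish, and ring opening of the 6-unsubstituted pyrone by attack at C6 or C2 may then consume the material. The fallback installs the pyrone bromine first and uses a stronger acceptor. It sets out from 3. Bromination with NBS (MeCN, 0 °C) at the 1,3-dicarbonyl-like C3 should give 3-bromo-4-hydroxy-2H-pyran-2-one F4. Deoxybromination (Bu4NBr, P2O5, toluene, 100 °C) should give 3,4-dibromo-2H-pyran-2-one F5, whose C4 is made more electrophilic by the α-bromine, as in 3,4-dihalofuranones. Addition–elimination of the phenoxide of 2 (K2CO3, DMF, rt) at C4 then comes back to the route at 6, and step 4 is no longer needed.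

Step 2. The 6-unsubstituted pyrone may degrade under hot dehydrating acid, or the phosphate-to-bromide exchange may stay incomplete. The fallback replaces deoxyhalogenation by mild O-sulfonylation. It sets out from 3. TsCl and Et3N in CH2Cl2 at 0 °C should give 2-oxo-2H-pyran-4-yl 4-methylbenzenesulfonate F6. Addition–elimination of the phenoxide of 2 (K2CO3, DMF, rt) at C4 then expels the sulfonate and comes back to the route at 5; sulfonyl transfer to the phenoxide is the side path to watch.

**Further compounds**

F1 | step 5 | 1,2,3-tribromo-4-(2-bromo-4-nitrophenoxy)-5-methoxybenzene | COc1cc(Br)c(Br)c(Br)c1Oc1ccc(cc1Br)[N+](=O)[O-]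
F2 | step 5 | 3-bromo-4-(2,3,4-tribromo-6-methoxyphenoxy)aniline | COc1cc(Br)c(Br)c(Br)c1Oc1ccc(N)cc1Br
F3 | step 5 | 3-bromo-4-(2,3,4-tribromo-6-methoxyphenoxy)benzenediazonium bromide | COc1cc(Br)c(Br)c(Br)c1Oc1ccc(cc1Br)[N+]#N.[Br-]
F4 | step 3 | 3-bromo-4-hydroxy-2H-pyran-2-one | OC1=C(Br)C(=O)OC=C1
F5 | step 3 | 3,4-dibromo-2H-pyran-2-one | BrC1=C(Br)C(=O)OC=C1
F6 | step 2 | 2-oxo-2H-pyran-4-yl 4-methylbenzenesulfonate | Cc1ccc(cc1)S(=O)(=O)OC1=CC(=O)OC=C1
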